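## Retrosynthetic overview

- The target is cut at the CH2–CH2 bond between the isopropenyl methyl carbon of (R)-limonene and C1 of the side chain: a (Z)-C25 allylic chloride plus C10-lithiated (R)-limonene. No ring is built; the cyclohexene ring and its stereocentre come with (R)-limonene.
- The (Z)-allylic chloride comes from a (Z)-enoate, and that from an (E)-enol triflate. The key disconnection is the enol C3–O bond: stereoselective O-triflation of a β-keto ester stores the olefin geometry, and OTf is then exchanged for CH3 with retention.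
- The β-keto ester comes from a saturated C23 methyl ketone (C-methoxycarbonylation), and that from all-E-geranylgeranylacetone by one exhaustive asymmetric hydrogenation that sets the three methyl stereocentres.

Assumption: 1 is bought as the single 5E,9E,13E isomer (the all-E component of commercial teprenone).

Catalyst of step 1: [Ir(cod)(L)][B(ArF)4], with cod = 1,5-cyclooctadiene and ArF = 3,5-bis(trifluoromethyl)phenyl. L = 2-phenyl-7-[bis(2-methylphenyl)phosphanyloxy]-6,7-dihydro-5H-cyclopenta[b]pyridine, used as the enantiomer that reduces (2E,6E)-farnesol to (3S,7S)-3,7,11-trimethyldodecan-1-ol.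

## Route

Step 1
Reactants: 1 (5E,9E,13E)-6,10,14,18-tetramethylnonadeca-5,9,13,17-tetraen-2-one
Product: 2 (6S,10S,14S)-6,10,14,18-tetramethylnonadecan-2-one
Conditions: H2 (50 bar), 1 mol% [Ir(cod)(L)][B(ArF)4], CH2Cl2, 25 °C, 24 h
Reagents that add atoms: none
Why: Proposed new method: exhaustive asymmetric hydrogenation of a tetraenyl methyl ketone that creates three remote methyl stereocentres in one operation has not been shown; the cationic monovalent iridium precatalyst is turned by H2 into an iridium dihydride that binds each E-configured CH2–C(CH3)=CH–CH2 unit in the same quadrant orientation whatever the distant groups are, so one catalyst hand delivers H2 to the same enantioface of the 5,6-, 9,10- and 13,14-olefins (6S,10S,14S) and also saturates the terminal isopropylidene, while the weakly basic ketone does not compete for the metal in CH2Cl2; closest known reaction type: Ir–P,N-catalysed asymmetric hydrogenation of unfunctionalised trisubstituted olefins as practised on farnesol and tocotrienyl acetates, where two such centres are set.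

Step 2
Reactants: 2 (6S,10S,14S)-6,10,14,18-tetramethylnonadecan-2-one
Product: 4 methyl (7S,11S,15S)-7,11,15,19-tetramethyl-3-oxoicosanoate, via sodium enolate 3 (not isolated)
Conditions: NaH (2.5 equiv), (MeO)2CO (4 equiv), THF, reflux, slow addition of 2; AcOH quench
Reagents that add atoms: dimethyl carbonate, COC(=O)OC; sodium hydride, [Na+].[H-] (sodium of 3 only)
Why: Crossed Claisen condensation (C-methoxycarbonylation) takes place at the methyl group because only that regioisomer is drained irreversibly as the stabilised enolate 3, and the three stereocentres are remote from any acidic position.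

Step 3
Reactants: 4 methyl (7S,11S,15S)-7,11,15,19-tetramethyl-3-oxoicosanoate
Product: 6 methyl (2E,7S,11S,15S)-7,11,15,19-tetramethyl-3-{[(trifluoromethyl)sulfonyl]oxy}icos-2-enoate, via ammonium enolate 5 (not isolated)
Conditions: Tf2O (2.5 equiv), 25% aq Me4NOH (5 equiv), hexane, 5 °C, fast stirring
Reagents that add atoms: triflic anhydride, O=S(=O)(OS(=O)(=O)C(F)(F)F)C(F)(F)F; tetramethylammonium hydroxide, C[N+](C)(C)C.[OH-] (cation of 5 only)
Why: O-Sulfonylation of a β-keto ester enolate is the stereodefining C–O bond formation: with the non-chelating Me4N+ counter-ion the enolate 5 adopts the dipole-minimised W geometry, so triflation gives the (E)-enol triflate with OTf trans to CO2Me, which encodes the later Z-olefin.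

Step 4
Reactants: 6 methyl (2E,7S,11S,15S)-7,11,15,19-tetramethyl-3-{[(trifluoromethyl)sulfonyl]oxy}icos-2-enoate
Product: 7 methyl (2Z,7S,11S,15S)-3,7,11,15,19-pentamethylicos-2-enoate
Conditions: MeMgBr (1.4 equiv), 5 mol% Fe(acac)3, THF/NMP, −30 °C, 20 min
Reagents that add atoms: methylmagnesium bromide, C[Mg]Br
Why: Iron-catalysed Kumada-type cross-coupling of an alkenyl triflate proceeds with retention at the sp2 carbon, so CH3 takes the place of OTf and the alkyl chain stays cis to the ester (2Z), while the ester is not attacked at −30 °C.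

Step 5
Reactants: 7 methyl (2Z,7S,11S,15S)-3,7,11,15,19-pentamethylicos-2-enoate
Product: 9 (2Z,7S,11S,15S)-3,7,11,15,19-pentamethylicos-2-en-1-ol, via Z-enal 8 (not isolated)
Conditions: i-Bu2AlH (2.5 equiv), CH2Cl2, −78 → 0 °C; aq potassium sodium tartrate
Reagents that add atoms: none
Why: 1,2-Hydride reduction of the α,β-unsaturated ester by the aluminium hydride at low temperature goes through enal 8 to the allylic alcohol without conjugate reduction or Z/E isomerisation.

Step 6
Reactants: 9 (2Z,7S,11S,15S)-3,7,11,15,19-pentamethylicos-2-en-1-ol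
Product: 11 (2Z,7S,11S,15S)-1-chloro-3,7,11,15,19-pentamethylicos-2-ene, via allylic mesylate 10 (not isolated)
Conditions: MsCl (1.3 equiv), LiCl (3 equiv), 2,4,6-collidine (1.5 equiv), DMF, 0 °C
Reagents that add atoms: lithium chloride, [Li+].[Cl-]; methanesulfonyl chloride, CS(=O)(=O)Cl (mesyl group of 10, and chloride for the chloride pool)
Why: In situ mesylation and SN2 displacement by chloride at the primary allylic carbon (Collington–Meyers chlorination) give the allylic chloride without allylic transposition or loss of the Z geometry.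

Step 7
Reactants: 11 (2Z,7S,11S,15S)-1-chloro-3,7,11,15,19-pentamethylicos-2-ene; 12 (R)-limonene, (4R)-1-methyl-4-(prop-1-en-2-yl)cyclohex-1-ene
Product: 14 (4R)-1-methyl-4-[(5Z,10S,14S,18S)-6,10,14,18,22-pentamethyltricosa-1,5-dien-2-yl]cyclohex-1-ene, via 10-lithiolimonene 13 (not isolated)
Conditions: 12 (3 equiv), n-BuLi (2.5 equiv), TMEDA (2.5 equiv), hexane, 25 °C, 24 h; then 11 (1 equiv), THF, −78 → 0 °C
Reagents that add atoms: n-butyllithium, [Li]CCCC (lithium of 13 only; nothing from it remains in 14)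
Why: Kinetic allylic metalation of the isopropenyl methyl group by n-BuLi·TMEDA gives the 2-substituted allyllithium 13, whose two termini are equivalent, and its SN2 alkylation by the primary allylic chloride (allyl–allyl coupling) forms the last C–C bond without touching the ring stereocentre, which is never deprotonated, or the Z-olefin.

## Compound list

1 | (5E,9E,13E)-6,10,14,18-tetramethylnonadeca-5,9,13,17-tetraen-2-one (all-E-geranylgeranylacetone) | CC(=O)CC/C=C(\C)CC/C=C(\C)CC/C=C(\C)CCC=C(C)C | starting material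
2 | (6S,10S,14S)-6,10,14,18-tetramethylnonadecan-2-one | CC(=O)CCC[C@@H](C)CCC[C@@H](C)CCC[C@@H](C)CCCC(C)C | intermediate
3 | sodium (2Z,7S,11S,15S)-1-methoxy-7,11,15,19-tetramethyl-1-oxoicos-2-en-3-olate (chelated sodium enolate of 4) | [Na+].COC(=O)/C=C(\[O-])CCC[C@@H](C)CCC[C@@H](C)CCC[C@@H](C)CCCC(C)C | intermediate
4 | methyl (7S,11S,15S)-7,11,15,19-tetramethyl-3-oxoicosanoate | COC(=O)CC(=O)CCC[C@@H](C)CCC[C@@H](C)CCC[C@@H](C)CCCC(C)C | intermediate
5 | tetramethylammonium (2E,7S,11S,15S)-1-methoxy-7,11,15,19-tetramethyl-1-oxoicos-2-en-3-olate (W-shaped enolate of 4) | C[N+](C)(C)C.COC(=O)/C=C(/[O-])CCC[C@@H](C)CCC[C@@H](C)CCC[C@@H](C)CCCC(C)C | intermediate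
6 | methyl (2E,7S,11S,15S)-7,11,15,19-tetramethyl-3-{[(trifluoromethyl)sulfonyl]oxy}icos-2-enoate | COC(=O)/C=C(/OS(=O)(=O)C(F)(F)F)CCC[C@@H](C)CCC[C@@H](C)CCC[C@@H](C)CCCC(C)C | intermediate
7 | methyl (2Z,7S,11S,15S)-3,7,11,15,19-pentamethylicos-2-enoate | COC(=O)/C=C(/C)CCC[C@@H](C)CCC[C@@H](C)CCC[C@@H](C)CCCC(C)C | intermediate
8 | (2Z,7S,11S,15S)-3,7,11,15,19-pentamethylicos-2-enal | O=C/C=C(/C)CCC[C@@H](C)CCC[C@@H](C)CCC[C@@H](C)CCCC(C)C | intermediate
9 | (2Z,7S,11S,15S)-3,7,11,15,19-pentamethylicos-2-en-1-ol | OC/C=C(/C)CCC[C@@H](C)CCC[C@@H](C)CCC[C@@H](C)CCCC(C)C | intermediate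
10 | (2Z,7S,11S,15S)-3,7,11,15,19-pentamethylicos-2-en-1-yl methanesulfonate | CS(=O)(=O)OC/C=C(/C)CCC[C@@H](C)CCC[C@@H](C)CCC[C@@H](C)CCCC(C)C | intermediate
11 | (2Z,7S,11S,15S)-1-chloro-3,7,11,15,19-pentamethylicos-2-ene | ClC/C=C(/C)CCC[C@@H](C)CCC[C@@H](C)CCC[C@@H](C)CCCC(C)C | intermediate
12 | (R)-limonene, (4R)-1-methyl-4-(prop-1-en-2-yl)cyclohex-1-ene | CC(=C)[C@H]1CC=C(C)CC1 | starting material
13 | 10-lithiolimonene, {2-[(1R)-4-methylcyclohex-3-en-1-yl]prop-2-en-1-yl}lithium (TMEDA complex) | [Li]CC(=C)[C@H]1CC=C(C)CC1 | intermediate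
14 | (4R)-1-methyl-4-[(5Z,10S,14S,18S)-6,10,14,18,22-pentamethyltricosa-1,5-dien-2-yl]cyclohex-1-ene | C=C(CC/C=C(/C)CCC[C@@H](C)CCC[C@@H](C)CCC[C@@H](C)CCCC(C)C)[C@H]1CC=C(C)CC1 | target

## Step count and risks

Total step count: 7. Longest linear sequence: 7 (1 → 2 → 4 → 6 → 7 → 9 → 11 → 14); 12 enters in the last step.

Most likely to fail:

**Step 1 (the proposed new step).** Four C=C bonds must be reduced completely, three of them with the same facial sense, in the presence of a free ketone. One under-reduced olefin or one leaky centre gives diastereomers that cannot be separated later. The fallback uses known chemistry, sets out from 1 and comes back at 2. The ketone is masked as its dimethyl ketal, (5E,9E,13E)-2,2-dimethoxy-6,10,14,18-tetramethylnonadeca-5,9,13,17-tetraene F1 (HC(OMe)3, MeOH, cat. pyridinium p-toluenesulfonate, 25 °C). F1 is hydrogenated with the same iridium complex (H2, 50 bar, CH2Cl2), the ketal-protected form being the substrate class for which this exhaustive hydrogenation is established on the lower polyprenyl ketone homologues. This gives (6S,10S,14S)-2,2-dimethoxy-6,10,14,18-tetramethylnonadecane F2, and aqueous HCl in THF releases 2.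

**Step 3.** The E:Z ratio of the enol triflate with a long lipophilic chain may fall short, and every molecule of (Z)-triflate ends as the E-olefin after step 4. The fallback sets out from 2 and comes back at 7 with stereospecific alkyne chemistry. In one flask (LDA, THF, −78 °C; ClP(O)(OEt)2; then LDA, 2.3 equiv, −78 → 0 °C), 2 passes through the kinetic enol phosphate, diethyl (6S,10S,14S)-6,10,14,18-tetramethylnonadec-1-en-2-yl phosphate F3. Elimination gives the acetylide, lithium (6S,10S,14S)-6,10,14,18-tetramethylnonadec-1-yn-1-ide F4, which is trapped with ClCO2Me as the ynoate, methyl (7S,11S,15S)-7,11,15,19-tetramethylicos-2-ynoate F5. Syn addition of Me2CuLi (THF, −78 °C, MeOH quench at −78 °C) puts CH3 and H on the same side and gives 7.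

**Step 7.** The strongly basic allyllithium can cause elimination, SN2′ attack or Wurtz-type coupling of 11. The fallback reverses the polarity; it sets out from 11 and 12 (through 13) and comes back at 14. Chloride 11 and PhSO2Na (DMF, 25 °C) give the allylic sulfone, {[(2Z,7S,11S,15S)-3,7,11,15,19-pentamethylicos-2-en-1-yl]sulfonyl}benzene F6. Separately, 13 is quenched with C2Cl6 to give (4R)-4-(3-chloroprop-1-en-2-yl)-1-methylcyclohex-1-ene F7. The α-sulfonyl carbanion of F6 (n-BuLi, THF, −78 °C) is alkylated by F7 to the coupled sulfone, {[(5Z,10S,14S,18S)-6,10,14,18,22-pentamethyl-2-[(1R)-4-methylcyclohex-3-en-1-yl]tricosa-1,5-dien-4-yl]sulfonyl}benzene F8 (both epimers at the sulfonyl carbon). Reductive desulfonylation with LiBHEt3 and catalytic PdCl2(dppp) (dppp = 1,3-bis(diphenylphosphino)propane) in THF at 0 °C gives 14.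

Further compounds
F1 | step 1 | (5E,9E,13E)-2,2-dimethoxy-6,10,14,18-tetramethylnonadeca-5,9,13,17-tetraene | COC(C)(OC)CC/C=C(\C)CC/C=C(\C)CC/C=C(\C)CCC=C(C)C
F2 | step 1 | (6S,10S,14S)-2,2-dimethoxy-6,10,14,18-tetramethylnonadecane | COC(C)(OC)CCC[C@@H](C)CCC[C@@H](C)CCC[C@@H](C)CCCC(C)C
F3 | step 3 | diethyl (6S,10S,14S)-6,10,14,18-tetramethylnonadec-1-en-2-yl phosphate | C=C(OP(=O)(OCC)OCC)CCC[C@@H](C)CCC[C@@H](C)CCC[C@@H](C)CCCC(C)C
F4 | step 3 | lithium (6S,10S,14S)-6,10,14,18-tetramethylnonadec-1-yn-1-ide | [Li]C#CCCC[C@@H](C)CCC[C@@H](C)CCC[C@@H](C)CCCC(C)C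
F5 | step 3 | methyl (7S,11S,15S)-7,11,15,19-tetramethylicos-2-ynoate | COC(=O)C#CCCC[C@@H](C)CCC[C@@H](C)CCC[C@@H](C)CCCC(C)C
F6 | step 7 | {[(2Z,7S,11S,15S)-3,7,11,15,19-pentamethylicos-2-en-1-yl]sulfonyl}benzene | O=S(=O)(C/C=C(/C)CCC[C@@H](C)CCC[C@@H](C)CCC[C@@H](C)CCCC(C)C)c1ccccc1
F7 | step 7 | (4R)-4-(3-chloroprop-1-en-2-yl)-1-methylcyclohex-1-ene | C=C(CCl)[C@H]1CC=C(C)CC1
F8 | step 7 | {[(5Z,10S,14S,18S)-6,10,14,18,22-pentamethyl-2-[(1R)-4-methylcyclohex-3-en-1-yl]tricosa-1,5-dien-4-yl]sulfonyl}benzene | C=C(CC(/C=C(/C)CCC[C@@H](C)CCC[C@@H](C)CCC[C@@H](C)CCCC(C)C)S(=O)(=O)c1ccccc1)[C@H]1CC=C(C)CC1
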